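**Plan**
The retrosynthesis removes the sulfate from O7 and the ring B benzyl group, trades the C5 and C7 oxygens of ring A for fluorine, and then cuts ring C at O1–C8a and at C3–C4.
This works because O1, the C5 oxygen and the C7 oxygen all lie ortho or para to the C4 carbonyl on ring A, so each aryl C–O bond can arise by fluoride displacement on a symmetric 2,4,6-trifluorobenzoyl unit.
Forward, the enolate of the benzyl-protected ring B acetophenone is C-acylated by 2,4,6-trifluorobenzoyl chloride and the diketone closes ring C on an ortho fluoride; rings A and B are bought, ring C is the only ring made.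
The C5 and C7 fluorides are then exchanged for allyloxy groups (two molecules of allyl alcohol), the allyl groups are removed, O7 is sulfated while the chelated C5 hydroxyl stays free, and the benzyl ether is cleaved last.
The target has no stereocentre, so no stereocontrol is needed.

Key step: step 2

Assumption: the target is taken as the free hydrogen sulfate as drawn, so the route ends by protonating the sodium salt; the acid form should be kept cold and lyophilised at once, since aryl hydrogen sulfates hydrolyse under their own acidity.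

**Step 1**
Reactants: 1 3'-hydroxy-4'-methoxyacetophenone; 2 benzyl bromide
Product: 3 3'-(benzyloxy)-4'-methoxyacetophenone
Conditions: K2CO3, DMF, 50 °C
Reagents that add atoms: none
Why: Williamson ether synthesis, in which the phenoxide of 1 is alkylated by the benzylic bromide in an SN2 reaction while K2CO3 is too weak to enolise the methyl ketone.

**Step 2**
Reactants: 3 3'-(benzyloxy)-4'-methoxyacetophenone; 4 2,4,6-trifluorobenzoyl chloride
Product: 7 benzyl-protected 5,7-difluoroflavone (2-[3-(benzyloxy)-4-methoxyphenyl]-5,7-difluoro-4H-chromen-4-one), via lithium enolate 5 (not isolated), via trifluorophenyl diketone 6 (not isolated)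
Conditions: LiN(SiMe3)2 (2.2 equiv), THF, −78 °C; then 4, −78 to 0 °C; aq NH4Cl, crude 6 taken on; K2CO3, DMF, 60 °C
Reagents that add atoms: none
Why: LiN(SiMe3)2 turns ketone 3 into lithium enolate 5, whose carbon attacks acid chloride 4 in a Claisen-type C-acylation that forms C3–C4, and the second equivalent of base deprotonates diketone 6 as it forms so that the acylation neither reverses nor runs on to a triketone. After the quench, K2CO3 regenerates the diketone enolate, whose oxygen adds to a fluorine-bearing ortho carbon (the future C8a) to give a Meisenheimer adduct stabilised by the ortho carbonyl and the two other fluorines, and loss of fluoride forms O1–C8a. The closest known reaction type is the chromone and flavone synthesis by enolate acylation with a 2-fluorobenzoyl chloride followed by intramolecular SNAr, a fluoride counterpart of the Baker–Venkataraman route. Ring C closes by a six-membered addition–elimination, formally 6-exo-trig at the aromatic carbon, and no stereocentre is created. Carbon rather than oxygen acylation is secured by the lithium enolate in THF with excess base, which funnels material to the chelated lithium diketonate, and the choice of fluoride is secured because only the two symmetry-equivalent ortho fluorides are within reach of the enolate oxygen. The fluorides left at C5 and C7 stay activated by the C4 carbonyl for step 3, and the moderate temperature should keep DMF-derived dimethylamine from attacking them.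

**Step 3**
Reactants: 7 benzyl-protected 5,7-difluoroflavone; 8 allyl alcohol
Product: 10 5,7-bis(allyloxy)-2-[3-(benzyloxy)-4-methoxyphenyl]-4H-chromen-4-one, via 7-allyloxy-5-fluoro flavone 9 (not isolated)
Conditions: allyl alcohol (3 equiv), NaH (2.5 equiv), THF, 0 °C; then 7, THF–DMF, 0 to 50 °C
Reagents that add atoms: allyl alcohol (the second molecule of 8 that is incorporated), C=CCO
Why: Twofold intermolecular SNAr, in which two molecules of sodium allyloxide should displace first the para fluoride at C7 and then the ortho fluoride at C5 through Meisenheimer adducts stabilised by the C4 carbonyl, each with loss of fluoride, while the benzyl and methyl ethers are inert to alkoxide.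

**Step 4**
Reactants: 10 5,7-bis(allyloxy)-2-[3-(benzyloxy)-4-methoxyphenyl]-4H-chromen-4-one
Product: 12 3'-O-benzyldiosmetin (2-[3-(benzyloxy)-4-methoxyphenyl]-5,7-dihydroxy-4H-chromen-4-one), via 5-allyloxy-7-hydroxy flavone 11 (not isolated)
Conditions: Pd(PPh3)4 (5 mol %), morpholine (6 equiv), THF, rt
Reagents that add atoms: none
Why: Tsuji–Trost-type deallylation, in which zerovalent palladium ionises each aryl allyl ether to a π-allyl complex and a phenoxide (the more acidic 7-phenoxide is expected to leave first) and morpholine traps the allyl group, while the benzyl ether cannot ionise in this way and is kept.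

**Step 5**
Reactants: 12 3'-O-benzyldiosmetin
Product: 14 sodium 2-[3-(benzyloxy)-4-methoxyphenyl]-5-hydroxy-4-oxo-4H-chromen-7-yl sulfate, via pyridinium 7-sulfate 13 (not isolated)
Conditions: SO3·pyridine (2 equiv), pyridine, rt; then aq NaHCO3 (pH 8), C18 chromatography
Reagents that add atoms: sulfur trioxide–pyridine complex, [O-]S(=O)(=O)[n+]1ccccc1; sodium hydrogen carbonate, [Na+].OC([O-])=O
Why: O-sulfation of a phenol by an SO3–amine complex, in which the free and most acidic 7-hydroxyl attacks sulfur trioxide whereas the 5-hydroxyl is held in a hydrogen bond to the C4 carbonyl and should not react, and the bicarbonate work-up exchanges pyridinium for sodium without hydrolysing the sulfate.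

**Step 6**
Reactants: 14 sodium 2-[3-(benzyloxy)-4-methoxyphenyl]-5-hydroxy-4-oxo-4H-chromen-7-yl sulfate
Product: 16 luteolin 4'-methyl ether 7-sulfate (5-hydroxy-2-(3-hydroxy-4-methoxyphenyl)-4-oxo-4H-chromen-7-yl hydrogen sulfate), via sodium diosmetin 7-sulfate 15 (not isolated)
Conditions: H2 (1 atm), 10% Pd/C, MeOH–H2O, rt; filter; 1 M HCl (1.0 equiv), 0 °C; C18 cartridge (H2O, then MeOH); lyophilise
Reagents that add atoms: none
Why: Catalytic hydrogenolysis of the benzyl aryl ether on Pd/C, which should leave the aryl sulfate salt and the cross-conjugated C2–C3 double bond untouched at 1 atm, followed by protonation of the sulfate with one equivalent of strong acid and reversed-phase removal of the salt.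

**Compound list**
1 | 3'-hydroxy-4'-methoxyacetophenone | CC(=O)c1ccc(OC)c(O)c1 | starting material
2 | benzyl bromide | BrCc1ccccc1 | starting material
3 | 3'-(benzyloxy)-4'-methoxyacetophenone | CC(=O)c1ccc(OC)c(OCc2ccccc2)c1 | intermediate
4 | 2,4,6-trifluorobenzoyl chloride | O=C(Cl)c1c(F)cc(F)cc1F | starting material
5 | lithium 1-[3-(benzyloxy)-4-methoxyphenyl]ethen-1-olate (lithium enolate of 3) | [Li+].C=C([O-])c1ccc(OC)c(OCc2ccccc2)c1 | intermediate (not isolated)
6 | 1-[3-(benzyloxy)-4-methoxyphenyl]-3-(2,4,6-trifluorophenyl)propane-1,3-dione | O=C(CC(=O)c1c(F)cc(F)cc1F)c1ccc(OC)c(OCc2ccccc2)c1 | intermediate (not isolated)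
7 | 2-[3-(benzyloxy)-4-methoxyphenyl]-5,7-difluoro-4H-chromen-4-one | COc1ccc(-c2cc(=O)c3c(F)cc(F)cc3o2)cc1OCc1ccccc1 | intermediate
8 | allyl alcohol (prop-2-en-1-ol) | C=CCO | starting material
9 | 7-(allyloxy)-2-[3-(benzyloxy)-4-methoxyphenyl]-5-fluoro-4H-chromen-4-one | COc1ccc(-c2cc(=O)c3c(F)cc(OCC=C)cc3o2)cc1OCc1ccccc1 | intermediate (not isolated)
10 | 5,7-bis(allyloxy)-2-[3-(benzyloxy)-4-methoxyphenyl]-4H-chromen-4-one | COc1ccc(-c2cc(=O)c3c(OCC=C)cc(OCC=C)cc3o2)cc1OCc1ccccc1 | intermediate
11 | 5-(allyloxy)-2-[3-(benzyloxy)-4-methoxyphenyl]-7-hydroxy-4H-chromen-4-one | COc1ccc(-c2cc(=O)c3c(OCC=C)cc(O)cc3o2)cc1OCc1ccccc1 | intermediate (not isolated)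
12 | 2-[3-(benzyloxy)-4-methoxyphenyl]-5,7-dihydroxy-4H-chromen-4-one (3'-O-benzyldiosmetin) | COc1ccc(-c2cc(=O)c3c(O)cc(O)cc3o2)cc1OCc1ccccc1 | intermediate
13 | pyridinium 2-[3-(benzyloxy)-4-methoxyphenyl]-5-hydroxy-4-oxo-4H-chromen-7-yl sulfate | COc1ccc(-c2cc(=O)c3c(O)cc(OS(=O)(=O)[O-])cc3o2)cc1OCc1ccccc1.c1cc[nH+]cc1 | intermediate (not isolated)
14 | sodium 2-[3-(benzyloxy)-4-methoxyphenyl]-5-hydroxy-4-oxo-4H-chromen-7-yl sulfate | COc1ccc(-c2cc(=O)c3c(O)cc(OS(=O)(=O)[O-])cc3o2)cc1OCc1ccccc1.[Na+] | intermediate
15 | sodium 5-hydroxy-2-(3-hydroxy-4-methoxyphenyl)-4-oxo-4H-chromen-7-yl sulfate | COc1ccc(-c2cc(=O)c3c(O)cc(OS(=O)(=O)[O-])cc3o2)cc1O.[Na+] | intermediate (not isolated)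
16 | luteolin 4'-methyl ether 7-sulfate (5-hydroxy-2-(3-hydroxy-4-methoxyphenyl)-4-oxo-4H-chromen-7-yl hydrogen sulfate) | COc1ccc(-c2cc(=O)c3c(O)cc(OS(=O)(=O)O)cc3o2)cc1O | target

**Count**
Total steps: 6. Longest linear sequence: 6 steps (1 → 3 → 7 → 10 → 12 → 14 → 16).

**Steps most likely to fail**

Step 3. The second fluoride displacement may stall once the first alkoxy group has entered, or allyloxide may add at C2 and open ring C. The fallback sets out from 7 and comes back at 12. One equivalent of sodium allyloxide in THF–DMF at −20 to 0 °C should stop at mono-ether 9, which is isolated this time. The C5 fluoride is then converted directly to the phenol with (E)-benzaldoxime and Cs2CO3 in DMSO at 60 °C. The less basic oximate adds at C5 to give the O-aryl oxime (E)-benzaldehyde O-{7-(allyloxy)-2-[3-(benzyloxy)-4-methoxyphenyl]-4-oxo-4H-chromen-5-yl}oxime F1. This fragments in the flask to benzonitrile and the phenoxide of 7-(allyloxy)-2-[3-(benzyloxy)-4-methoxyphenyl]-5-hydroxy-4H-chromen-4-one F2. Deallylation of F2 with Pd(PPh3)4 and morpholine, as in step 4, should give 12.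

Step 6. Hydrogenolysis of the anionic salt may be slow enough for the C2–C3 double bond to be saturated, and the sulfate may be lost during protonation. The fallback sets out from 12 and comes back at 16, carrying the sulfate as a neutral, chromatographable diester and avoiding hydrogen altogether. O7 is sulfated with 2,2,2-trichloroethyl chlorosulfate (Et3N, DMAP, THF, 0 °C) to give 2-[3-(benzyloxy)-4-methoxyphenyl]-5-hydroxy-4-oxo-4H-chromen-7-yl 2,2,2-trichloroethyl sulfate F3. The benzyl ether is cleaved with BCl3 and pentamethylbenzene in CH2Cl2 at −78 °C to give 5-hydroxy-2-(3-hydroxy-4-methoxyphenyl)-4-oxo-4H-chromen-7-yl 2,2,2-trichloroethyl sulfate F4. The trichloroethyl group is removed reductively with Zn dust and HCO2NH4 in MeOH to give ammonium 5-hydroxy-2-(3-hydroxy-4-methoxyphenyl)-4-oxo-4H-chromen-7-yl sulfate F5. Protonation of F5 (1 M HCl, 0 °C, C18 cartridge) should give 16.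

Step 2. The enolate may be acylated at oxygen or twice, and the acid chloride may be consumed by the amide base. The fallback sets out from 3 and 4 and comes back at 7, making the diketone by a route in which only carbon can be acylated. Ketone 3 is carboxylated with diallyl carbonate and NaH in THF at reflux to give allyl 3-[3-(benzyloxy)-4-methoxyphenyl]-3-oxopropanoate F6. Its chelated magnesium enolate (MgCl2, Et3N, MeCN, 0 °C to rt) is C-acylated by 4 to give racemic allyl 2-[3-(benzyloxy)-4-methoxybenzoyl]-3-oxo-3-(2,4,6-trifluorophenyl)propanoate F7. Pd(PPh3)4 and morpholine in THF at rt remove the allyl ester to give racemic 2-[3-(benzyloxy)-4-methoxybenzoyl]-3-oxo-3-(2,4,6-trifluorophenyl)propanoic acid F8, which should lose CO2 in the flask to give diketone 6. Diketone 6 is then cyclised with K2CO3 in DMF at 60 °C, as in step 2, to give 7.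

**Further compounds**
F1 | step 3 | (E)-benzaldehyde O-{7-(allyloxy)-2-[3-(benzyloxy)-4-methoxyphenyl]-4-oxo-4H-chromen-5-yl}oxime | COc1ccc(-c2cc(=O)c3c(O/N=C/c4ccccc4)cc(OCC=C)cc3o2)cc1OCc1ccccc1
F2 | step 3 | 7-(allyloxy)-2-[3-(benzyloxy)-4-methoxyphenyl]-5-hydroxy-4H-chromen-4-one | COc1ccc(-c2cc(=O)c3c(O)cc(OCC=C)cc3o2)cc1OCc1ccccc1
F3 | step 6 | 2-[3-(benzyloxy)-4-methoxyphenyl]-5-hydroxy-4-oxo-4H-chromen-7-yl 2,2,2-trichloroethyl sulfate | COc1ccc(-c2cc(=O)c3c(O)cc(OS(=O)(=O)OCC(Cl)(Cl)Cl)cc3o2)cc1OCc1ccccc1
F4 | step 6 | 5-hydroxy-2-(3-hydroxy-4-methoxyphenyl)-4-oxo-4H-chromen-7-yl 2,2,2-trichloroethyl sulfate | COc1ccc(-c2cc(=O)c3c(O)cc(OS(=O)(=O)OCC(Cl)(Cl)Cl)cc3o2)cc1O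
F5 | step 6 | ammonium 5-hydroxy-2-(3-hydroxy-4-methoxyphenyl)-4-oxo-4H-chromen-7-yl sulfate | COc1ccc(-c2cc(=O)c3c(O)cc(OS(=O)(=O)[O-])cc3o2)cc1O.[NH4+]
F6 | step 2 | allyl 3-[3-(benzyloxy)-4-methoxyphenyl]-3-oxopropanoate | C=CCOC(=O)CC(=O)c1ccc(OC)c(OCc2ccccc2)c1
F7 | step 2 | allyl 2-[3-(benzyloxy)-4-methoxybenzoyl]-3-oxo-3-(2,4,6-trifluorophenyl)propanoate (racemic) | C=CCOC(=O)C(C(=O)c1c(F)cc(F)cc1F)C(=O)c1ccc(OC)c(OCc2ccccc2)c1
F8 | step 2 | 2-[3-(benzyloxy)-4-methoxybenzoyl]-3-oxo-3-(2,4,6-trifluorophenyl)propanoic acid (racemic) | OC(=O)C(C(=O)c1c(F)cc(F)cc1F)C(=O)c1ccc(OC)c(OCc2ccccc2)c1
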